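**Quick number.** At 1.5 h the flask should have finished, because the east run at 0.12 M already read 0.2% starting material at 12.0 min, a shorter time than ours. So your hunch of a flat plateau stands, and the quick number is a yield.

| flask | starting material | partner | remark | time |
|---|---|---|---|---|
| east | 0.12 M | 1 equiv (fed, over 30 s) | run made earlier |  |
| north-west | 0.50 M | 1 equiv (fed, over 30 s) | run made earlier |  |
| south-east | 0.25 M | 2 equiv (fed, over 30 s) | run made earlier |  |
| flask | 0.25 M | 1.00 equiv (fed, over 30 s) |  | 1.5 h |

| run | time / min | starting material / % | target / % |
|---|---|---|---|
| east | 8.00 | 1.3 | 57.7 |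
| east | 12.0 | 0.2 | 60.0 |
| east | 15.0 | 1.6 | 64.0 |
| east | 25.0 | 0.9 | 63.5 |
| east | 40.0 | 0 | 64.2 |
| east | 60.0 | 1.2 | 65.7 |
| east | 90.0 | 1.1 | 62.5 |
| north-west | 12.0 | 0 | 76.5 |
| north-west | 25.0 | 0.5 | 76.0 |
| north-west | 40.0 | 1.3 | 75.3 |
| north-west | 50.0 | 0 | 77.1 |
| north-west | 60.0 | 0 | 77.5 |
| north-west | 80.0 | 0.4 | 78.8 |
| north-west | 90.0 | 0.4 | 77.4 |
| south-east | 8.00 | 0 | 78.4 |
| south-east | 15.0 | 0 | 77.1 |
| south-east | 25.0 | 0.3 | 79.2 |
| south-east | 50.0 | 0 | 77.3 |
| south-east | 90.0 | 0 | 77.9 |

(standard deviation of a reading: 1 percentage point)

1. which holds at 1.5 h: what has brought the reaction to rest, or that it has not come to rest (it is still moving / all of the starting material has reacted / forward and back rates have come level / the partner has run out first)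
2. how much of the starting material has reacted by 1.5 h
3. how much target there is at 1.5 h, in percent of the starting material charged

- what was read earlier has a scatter of 1 percentage point, one standard deviation
- the reaction counts as stopped when no species that holds the starting material changes by six tenths of a point or more over the second half of the time

**Our rule.** We suppose a fixed share of starting material is lost early. After that, target forms in proportion to partner while side product does not. Let the level point be the partner concentration at which both paths run equally, a selectivity factor in concentration units. Integrating gives: loss = fixed loss + (level point ÷ starting concentration) × G, where G is the natural logarithm of charged over remaining partner. The plateaus read 64.0% for east and 76.9% for north-west, so G is 1.02 and 1.47. Those two runs give a level point of 0.0233 M and a fixed loss of 16.2%. For the south-east run the rule gives a loss of 20.8%, against 22.0% read. G moves slowly, so we freeze it at the mean of the two values for the flask, which gives 72.2%. Refreshing G once gives 71.9%.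

**The forecast.** It says all of the starting material has reacted, with 100% reacted and 71% target, interpolated, and it also mentions “a fixed-loss ceiling near 85%”. Our figure lies 0.90 percentage points above it.

**The flask.** It gives 72.6% target with 100% reacted: all of the starting material has reacted. At the end of the feed it held 36.2% intermediate A and 31.5% intermediate B, but at 0.750 h each stands at 0%.

    starting material → side product (k = 0.0113 s⁻¹)
    starting material ⇌ intermediate A (K = 3.00, k = 0.103 s⁻¹)
    intermediate A ⇌ intermediate B (K = 2.50, k = 0.0396 s⁻¹)
    partner + intermediate B → target (k = 0.0637 L mol⁻¹ s⁻¹)

**Second flask.** With G refreshed in two rounds, the level point gives 79.9% target at 1.0 M of starting material, and that flask stands at 79.7%.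

All runs are calculated from invented constants; scatter was added.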